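**Strategy.** Ring A (the δ-lactone) is cut at the two bonds that flank its ester unit, spiro carbon–C(=O) and O–CH(acyl), so that the C(=O)–O unit becomes carbon dioxide. The spiro carbon is the α-carbon of the ring B ketone; the cis-fused keto lactone (rings B and C) is a latent β-keto acid dianion, and the three remaining carbons of ring A are a 1,3-bis-electrophile. In one flask the ketone is carboxylated with CO2, the dianion is C-alkylated on its convex face by an epoxy triflate, and the carboxyl group opens the epoxide with inversion. This three-component annulation builds ring A and sets the spiro centre and the O–CH centre; oxidation of the freed carbinol gives the target.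

Key step: step 11

Remarks:
- Ring A is the δ-lactone, ring B the cyclopentanone, ring C the γ-lactone. In the spiro compounds the cyclopenta[c]furan part has unprimed locants (C1 lactone carbonyl, O2, C3, C3a, C4, C5 spiro, C6 ketone, C6a) and ring A has primed locants (O1', C2' carbonyl, C3' = C5, C4', C5', C6').
- Assumption: the configuration of the carbinol carbon that ends as the isobutyryl carbonyl does not matter for the target. It is carried as the single (R) isomer that the matched aldol of step 7 should give.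
- Compounds 1, 2, 8, 9, 11 and 18 are taken as commercially available.

Step 1
Reactants: 1 cyclopent-2-en-1-one; 2 potassium trifluoro(prop-1-en-2-yl)borate
Product: 3 (3S)-3-(prop-1-en-2-yl)cyclopentan-1-one
Conditions: [Rh(cod)2]PF6 (3 mol %), (S)-BINAP, toluene/H2O, 105 °C
Reagents that add atoms: none
Why: Rhodium–BINAP-catalysed Hayashi–Miyaura 1,4-addition of the alkenylboron reagent to the cyclic enone should set C3 as (S), because the (S)-ligand is expected to deliver the alkenyl group to the same enone face as in the established aryl transfers.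

Step 2
Reactants: 3 (3S)-3-(prop-1-en-2-yl)cyclopentan-1-one
Product: 4 (3S)-3-(2-hydroxypropan-2-yl)cyclopentan-1-one
Conditions: Co(acac)2 (20 mol %), PhSiH3, O2 (1 atm), THF, rt; then aq. Na2S2O3
Reagents that add atoms: dioxygen (O=O)
Why: Mukaiyama hydration (hydrogen-atom transfer to the alkene, then O2 trapping of the tertiary radical) is Markovnikov-selective for the 1,1-disubstituted alkene, leaves the ketone alone and does not touch the stereocentre.

Step 3
Reactants: 4 (3S)-3-(2-hydroxypropan-2-yl)cyclopentan-1-one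
Product: 5 2-[(1S)-3-oxocyclopentyl]propan-2-yl 1H-imidazole-1-carboxylate
Conditions: CDI, DBU (cat.), MeCN, 50 °C
Reagents that add atoms: 1,1'-carbonyldiimidazole (O=C(n1ccnc1)n1ccnc1)
Why: Acyl transfer from CDI to the tertiary alcohol gives an activated carbonate that places the future lactone carbonyl on the oxygen next to the ring, with no stereocentre involved.

Step 4
Reactants: 5 2-[(1S)-3-oxocyclopentyl]propan-2-yl 1H-imidazole-1-carboxylate
Product: 7 (3aS,6aS)-3,3,6a-trimethyltetrahydro-1H-cyclopenta[c]furan-1,6(6aH)-dione, via sodium enolate of keto lactone 6 (not isolated)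
Conditions: NaH (2.2 equiv), THF, 0 → 50 °C; then MeI, 0 °C → rt
Reagents that add atoms: iodomethane (CI)
Why: Under equilibrating conditions the enolate on the substituted side undergoes an intramolecular Claisen-type C-acylation (5-exo-trig) that can only give the cis-fused γ-lactone and is driven by deprotonation of β-keto lactone 6, whose enolate is then C-methylated cis to H-3a because a trans-fused bicyclo[3.3.0] system is out of reach.

Step 5
Reactants: 8 (4S)-4-benzyl-1,3-oxazolidin-2-one; 9 3-methylbut-2-enoyl chloride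
Product: 10 (4S)-4-benzyl-3-(3-methylbut-2-enoyl)-1,3-oxazolidin-2-one
Conditions: n-BuLi, THF, −78 °C; then 9, −78 → 0 °C
Reagents that add atoms: none
Why: N-Acylation of the lithiated oxazolidinone with the acid chloride is the standard preparation of an Evans imide and leaves the auxiliary stereocentre untouched.

Step 6
Reactants: 11 3-methylbutanal
Product: 12 (2R)-3-methyl-1-oxobutan-2-yl benzoate
Conditions: (BzO)2, (R)-2-(triphenylmethyl)pyrrolidine (10 mol %), hydroquinone (10 mol %), THF, 0 °C; used without storage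
Reagents that add atoms: dibenzoyl peroxide (O=C(OOC(=O)c1ccccc1)c1ccccc1)
Why: Organocatalytic α-benzoyloxylation through the E-enamine, whose face next to the trityl group is shielded, should deliver the benzoyloxy group to the open face and give the (R) aldehyde.

Step 7
Reactants: 10 (4S)-4-benzyl-3-(3-methylbut-2-enoyl)-1,3-oxazolidin-2-one; 12 (2R)-3-methyl-1-oxobutan-2-yl benzoate
Product: 13 (4S)-4-benzyl-3-[(2S,3S,4R)-4-(benzoyloxy)-3-hydroxy-5-methyl-2-(prop-1-en-2-yl)hexanoyl]-1,3-oxazolidin-2-one
Conditions: Bu2BOTf, Et3N, CH2Cl2, −78 → 0 °C; then 12, −78 → 0 °C; pH 7 buffer, MeOH, H2O2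
Reagents that add atoms: none
Why: Evans syn aldol in which the Z boron dienolate of 10 reacts at its α-carbon through a closed chair transition state, so the (S)-benzyl auxiliary fixes C2 and C3 (syn) while the (R) aldehyde reacts in its matched non-chelation (polar Felkin–Anh) sense to make C3/C4 anti.

Step 8
Reactants: 13 (4S)-4-benzyl-3-[(2S,3S,4R)-4-(benzoyloxy)-3-hydroxy-5-methyl-2-(prop-1-en-2-yl)hexanoyl]-1,3-oxazolidin-2-one
Product: 14 (4S)-4-benzyl-3-[(2S,3S,4R)-4-(benzoyloxy)-3-(methanesulfonyloxy)-5-methyl-2-(prop-1-en-2-yl)hexanoyl]-1,3-oxazolidin-2-one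
Conditions: MsCl, pyridine, CH2Cl2, 0 °C
Reagents that add atoms: methanesulfonyl chloride (CS(Cl)(=O)=O)
Why: Sulfonylation of the only free hydroxyl with retention turns C3 into the leaving-group centre, and pyridine as a weak base should avoid β-elimination towards the imide.

Step 9
Reactants: 14 (4S)-4-benzyl-3-[(2S,3S,4R)-4-(benzoyloxy)-3-(methanesulfonyloxy)-5-methyl-2-(prop-1-en-2-yl)hexanoyl]-1,3-oxazolidin-2-one
Product: 16 (2R)-3-methyl-2-[(2R,3R)-3-(propan-2-yl)oxiran-2-yl]but-3-en-1-ol, via diol mesylate 15 (not isolated)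
Conditions: LiBH4, MeOH (1 equiv), THF, 0 °C → rt; then K2CO3, MeOH, rt
Reagents that add atoms: none
Why: Reductive removal of the auxiliary gives the primary alcohol and frees the C4 oxygen from its benzoate, and that alkoxide displaces the neighbouring mesylate (3-exo-tet Williamson-type closure, inversion at C3) to give the trans epoxide.

Step 10
Reactants: 16 (2R)-3-methyl-2-[(2R,3R)-3-(propan-2-yl)oxiran-2-yl]but-3-en-1-ol
Product: 17 (2R)-3-methyl-2-[(2R,3R)-3-(propan-2-yl)oxiran-2-yl]but-3-en-1-yl trifluoromethanesulfonate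
Conditions: Tf2O, 2,6-lutidine, CH2Cl2, −78 °C; used at once as a cold solution
Reagents that add atoms: trifluoromethanesulfonic anhydride (O=S(=O)(OS(=O)(=O)C(F)(F)F)C(F)(F)F)
Why: Triflation of the primary alcohol at low temperature with a hindered base leaves the epoxide and the alkene untouched and gives the 1,3-bis-electrophile.

Step 11
Reactants: 7 (3aS,6aS)-3,3,6a-trimethyltetrahydro-1H-cyclopenta[c]furan-1,6(6aH)-dione; 18 carbon dioxide; 17 (2R)-3-methyl-2-[(2R,3R)-3-(propan-2-yl)oxiran-2-yl]but-3-en-1-yl trifluoromethanesulfonate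
Product: 21 (3aS,5R,5'S,6'S,6aS)-6'-[(1R)-1-hydroxy-2-methylpropyl]-3,3,6a-trimethyl-5'-(prop-1-en-2-yl)hexahydrospiro[cyclopenta[c]furan-5,3'-oxane]-1,2',6-trione, via lithium keto carboxylate 19 (not isolated), via alkylated epoxy keto acid 20 (not isolated)
Conditions: LiN(SiMe3)2 (1.05 equiv), THF, −78 °C; CO2 (excess), −78 → 0 °C, then Ar purge; LiN(SiMe3)2 (1.1 equiv), −78 °C; 17 (1.2 equiv), −78 → −20 °C; then (±)-CSA (excess), 0 °C → rt
Reagents that add atoms: none
Why: LiN(SiMe3)2 forms the only enolate that 7 can give (at C5), CO2 traps it at carbon as lithium β-keto carboxylate 19, a second equivalent of base gives the lithium-chelated enolate–carboxylate dianion, the primary triflate of 17 alkylates this at carbon to 20, and acid then lets the carboxyl oxygen open the activated epoxide to 21. The closest known reaction types are the carboxylation of ketone enolates with CO2, the C-alkylation of chelated β-keto acid dianions (carboxylation–alkylation) and the acid-mediated lactonisation of epoxy acids, here telescoped into a formal three-component annulation. Ring A is closed by a 6-exo-tet SN2 attack of the carboxyl oxygen on the epoxide carbon C6', anti to the epoxide oxygen. The spiro centre is set in the C-alkylation, where the electrophile should approach the planar enolate from the convex face of the cis-bicyclo[3.3.0] system (syn to H-3a and the angular methyl, anti to ring C), which leaves the CO2-derived carbon on the concave face; C6' is set by inversion at the (R) epoxide carbon, C5' comes unchanged from 17 and the carbinol carbon keeps its configuration. The step needs carboxylation before alkylation (secured by the order of addition), C- over O-alkylation and substitution over elimination at the triflate (lithium chelation in THF at low temperature, high SN2 reactivity of a primary triflate), and 6-exo over 7-endo opening (ring size, equal substitution of both epoxide carbons).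

Step 12
Reactants: 21 (3aS,5R,5'S,6'S,6aS)-6'-[(1R)-1-hydroxy-2-methylpropyl]-3,3,6a-trimethyl-5'-(prop-1-en-2-yl)hexahydrospiro[cyclopenta[c]furan-5,3'-oxane]-1,2',6-trione
Product: 22 (3aS,5R,5'S,6'S,6aS)-3,3,6a-trimethyl-6'-(2-methylpropanoyl)-5'-(prop-1-en-2-yl)hexahydrospiro[cyclopenta[c]furan-5,3'-oxane]-1,2',6-trione (CNP0216954.1)
Conditions: Dess–Martin periodinane, NaHCO3, CH2Cl2, 0 °C → rt
Reagents that add atoms: none
Why: Dess–Martin oxidation of the secondary alcohol to the ketone under buffered, non-basic conditions should not epimerise the adjacent acyloxy-bearing C6' and leaves the alkene, the ring B ketone and both lactones intact.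

**Compound list**

1 | cyclopent-2-en-1-one | O=C1C=CCC1 | starting material
2 | potassium trifluoro(prop-1-en-2-yl)borate | [K+].C=C(C)[B-](F)(F)F | starting material
3 | (3S)-3-(prop-1-en-2-yl)cyclopentan-1-one | O=C1CC[C@H](C(C)=C)C1 | intermediate
4 | (3S)-3-(2-hydroxypropan-2-yl)cyclopentan-1-one | O=C1CC[C@H](C(C)(C)O)C1 | intermediate
5 | 2-[(1S)-3-oxocyclopentyl]propan-2-yl 1H-imidazole-1-carboxylate | O=C1CC[C@H](C(C)(C)OC(=O)n2ccnc2)C1 | intermediate
6 | (3aS,6aS)-3,3-dimethyltetrahydro-1H-cyclopenta[c]furan-1,6(6aH)-dione, present as its sodium enolate | C1C[C@@H]2C(C)(C)OC(=O)[C@@H]2C1=O | intermediate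
7 | (3aS,6aS)-3,3,6a-trimethyltetrahydro-1H-cyclopenta[c]furan-1,6(6aH)-dione | C1C[C@@H]2C(C)(C)OC(=O)[C@]2(C)C1=O | intermediate
8 | (4S)-4-benzyl-1,3-oxazolidin-2-one | O=C1N[C@@H](Cc2ccccc2)CO1 | starting material
9 | 3-methylbut-2-enoyl chloride | CC(C)=CC(Cl)=O | starting material
10 | (4S)-4-benzyl-3-(3-methylbut-2-enoyl)-1,3-oxazolidin-2-one | CC(C)=CC(=O)N1[C@@H](Cc2ccccc2)COC1=O | intermediate
11 | 3-methylbutanal | CC(C)CC=O | starting material
12 | (2R)-3-methyl-1-oxobutan-2-yl benzoate | O=C[C@H](OC(=O)c1ccccc1)C(C)C | intermediate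
13 | (4S)-4-benzyl-3-[(2S,3S,4R)-4-(benzoyloxy)-3-hydroxy-5-methyl-2-(prop-1-en-2-yl)hexanoyl]-1,3-oxazolidin-2-one | O=C(N1[C@@H](Cc2ccccc2)COC1=O)[C@@H](C(C)=C)[C@H](O)[C@H](OC(=O)c1ccccc1)C(C)C | intermediate
14 | (4S)-4-benzyl-3-[(2S,3S,4R)-4-(benzoyloxy)-3-(methanesulfonyloxy)-5-methyl-2-(prop-1-en-2-yl)hexanoyl]-1,3-oxazolidin-2-one | O=C(N1[C@@H](Cc2ccccc2)COC1=O)[C@@H](C(C)=C)[C@H](OS(C)(=O)=O)[C@H](OC(=O)c1ccccc1)C(C)C | intermediate
15 | (2R,3S,4R)-1,4-dihydroxy-5-methyl-2-(prop-1-en-2-yl)hexan-3-yl methanesulfonate | OC[C@@H](C(C)=C)[C@H](OS(C)(=O)=O)[C@H](O)C(C)C | intermediate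
16 | (2R)-3-methyl-2-[(2R,3R)-3-(propan-2-yl)oxiran-2-yl]but-3-en-1-ol | OC[C@@H](C(C)=C)[C@H]1O[C@@H]1C(C)C | intermediate
17 | (2R)-3-methyl-2-[(2R,3R)-3-(propan-2-yl)oxiran-2-yl]but-3-en-1-yl trifluoromethanesulfonate | FC(F)(F)S(=O)(=O)OC[C@@H](C(C)=C)[C@H]1O[C@@H]1C(C)C | intermediate
18 | carbon dioxide | O=C=O | starting material
19 | lithium (3aS,6aS)-3,3,6a-trimethyl-1,6-dioxohexahydro-1H-cyclopenta[c]furan-5-carboxylate (C5 not defined) | [Li+].[O-]C(=O)C1C[C@@H]2C(C)(C)OC(=O)[C@]2(C)C1=O | intermediate
20 | (3aS,5R,6aS)-3,3,6a-trimethyl-5-{(2S)-3-methyl-2-[(2R,3R)-3-(propan-2-yl)oxiran-2-yl]but-3-en-1-yl}-1,6-dioxohexahydro-1H-cyclopenta[c]furan-5-carboxylic acid, first formed as its lithium salt | OC(=O)[C@]1(C[C@@H](C(C)=C)[C@H]2O[C@@H]2C(C)C)C[C@@H]3C(C)(C)OC(=O)[C@]3(C)C1=O | intermediate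
21 | (3aS,5R,5'S,6'S,6aS)-6'-[(1R)-1-hydroxy-2-methylpropyl]-3,3,6a-trimethyl-5'-(prop-1-en-2-yl)hexahydrospiro[cyclopenta[c]furan-5,3'-oxane]-1,2',6-trione | C=C(C)[C@@H]1C[C@]2(C[C@@H]3C(C)(C)OC(=O)[C@]3(C)C2=O)C(=O)O[C@@H]1[C@H](O)C(C)C | intermediate
22 | (3aS,5R,5'S,6'S,6aS)-3,3,6a-trimethyl-6'-(2-methylpropanoyl)-5'-(prop-1-en-2-yl)hexahydrospiro[cyclopenta[c]furan-5,3'-oxane]-1,2',6-trione (CNP0216954.1) | C=C(C)[C@@H]1C[C@]2(C[C@@H]3C(C)(C)OC(=O)[C@]3(C)C2=O)C(=O)O[C@@H]1C(=O)C(C)C | target

**Step count.** Total: 12 steps. Longest linear sequence: 7 steps (steps 6, 7, 8, 9, 10, 11, 12).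

**Steps most likely to fail**

1. Step 11. The dianion may act as a base and eliminate triflic acid from 17 (its β-hydrogen is allylic), alkylate on oxygen, or be quenched by proton transfer, and the β-keto acid may lose CO2 before the ring closes. The fallback sets out from 7 and puts the carboxyl carbon in first as an ester. LiN(SiMe3)2 (2 equiv) and di-tert-butyl dicarbonate in THF at −78 °C should give tert-butyl (3aS,6aS)-3,3,6a-trimethyl-1,6-dioxohexahydro-1H-cyclopenta[c]furan-5-carboxylate F1. Its much less basic caesium enolate (Cs2CO3, DMF, 0 °C → rt) is alkylated by 17 on the convex face to tert-butyl (3aS,5R,6aS)-3,3,6a-trimethyl-5-{(2S)-3-methyl-2-[(2R,3R)-3-(propan-2-yl)oxiran-2-yl]but-3-en-1-yl}-1,6-dioxohexahydro-1H-cyclopenta[c]furan-5-carboxylate F2. TFA in CH2Cl2 at 0 °C then lets the ester carbonyl open the protonated epoxide at C6' with inversion and loss of 2-methylpropene. This comes back to the route at 21.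

2. Step 4. Acylation may go through the less substituted enolate to a bridged lactone, the enolate may condense with a second molecule, or the β-keto lactone enolate may be methylated on oxygen. The fallback sets out from 2 and carries the carboxyl group on the enone from the start. Commercial methyl 2-oxocyclopentane-1-carboxylate is selenenylated (PhSeCl, pyridine, CH2Cl2) to methyl 2-oxo-1-(phenylselanyl)cyclopentane-1-carboxylate F3. Oxidative elimination (H2O2) gives methyl 5-oxocyclopent-1-ene-1-carboxylate F4. Addition of 2 under the conditions of step 1 should give methyl (2S)-5-oxo-2-(prop-1-en-2-yl)cyclopentane-1-carboxylate F5. MeI with K2CO3 in acetone methylates it anti to the isopropenyl group to methyl (1S,2R)-1-methyl-5-oxo-2-(prop-1-en-2-yl)cyclopentane-1-carboxylate F6. TfOH in CH2Cl2 at 0 °C protonates the alkene, and the cis ester traps the tertiary cation with loss of its methyl group. This comes back to the route at 7.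

3. Step 7. The dienolate may react at its γ-carbon, facial selectivity may erode if the aldehyde is the mismatched partner, and the α-benzoyloxy aldehyde may epimerise or suffer acyl migration. The fallback sets out from 12 and replaces the auxiliary aldol by a substrate-controlled allylation. Barbier reaction of 12 with (E)-4-bromo-3-methylbut-2-en-1-yl acetate and In powder in THF/H2O should react at the γ-carbon of the allyl metal through a chair transition state (anti crotyl-type relation) under non-chelation control by the benzoyloxy centre, giving (2R,3S,4R)-1-acetoxy-3-hydroxy-5-methyl-2-(prop-1-en-2-yl)hexan-4-yl benzoate F7. MsCl and pyridine give (2R,3S,4R)-1-acetoxy-3-(methanesulfonyloxy)-5-methyl-2-(prop-1-en-2-yl)hexan-4-yl benzoate F8. K2CO3 in MeOH removes both esters and closes the epoxide with inversion. This comes back to the route at 16.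

**Further compounds**

F1 | step 11 | tert-butyl (3aS,6aS)-3,3,6a-trimethyl-1,6-dioxohexahydro-1H-cyclopenta[c]furan-5-carboxylate | CC(C)(C)OC(=O)C1C[C@@H]2C(C)(C)OC(=O)[C@]2(C)C1=O
F2 | step 11 | tert-butyl (3aS,5R,6aS)-3,3,6a-trimethyl-5-{(2S)-3-methyl-2-[(2R,3R)-3-(propan-2-yl)oxiran-2-yl]but-3-en-1-yl}-1,6-dioxohexahydro-1H-cyclopenta[c]furan-5-carboxylate | CC(C)(C)OC(=O)[C@]1(C[C@@H](C(C)=C)[C@H]2O[C@@H]2C(C)C)C[C@@H]3C(C)(C)OC(=O)[C@]3(C)C1=O
F3 | step 4 | methyl 2-oxo-1-(phenylselanyl)cyclopentane-1-carboxylate | COC(=O)C1([Se]c2ccccc2)CCCC1=O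
F4 | step 4 | methyl 5-oxocyclopent-1-ene-1-carboxylate | COC(=O)C1=CCCC1=O
F5 | step 4 | methyl (2S)-5-oxo-2-(prop-1-en-2-yl)cyclopentane-1-carboxylate | COC(=O)C1C(=O)CC[C@@H]1C(C)=C
F6 | step 4 | methyl (1S,2R)-1-methyl-5-oxo-2-(prop-1-en-2-yl)cyclopentane-1-carboxylate | COC(=O)[C@]1(C)C(=O)CC[C@@H]1C(C)=C
F7 | step 7 | (2R,3S,4R)-1-acetoxy-3-hydroxy-5-methyl-2-(prop-1-en-2-yl)hexan-4-yl benzoate | CC(=O)OC[C@@H](C(C)=C)[C@H](O)[C@H](OC(=O)c1ccccc1)C(C)C
F8 | step 7 | (2R,3S,4R)-1-acetoxy-3-(methanesulfonyloxy)-5-methyl-2-(prop-1-en-2-yl)hexan-4-yl benzoate | CC(=O)OC[C@@H](C(C)=C)[C@H](OS(C)(=O)=O)[C@H](OC(=O)c1ccccc1)C(C)C
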